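## Analysis of the target

Target 20 is 6-hydroxykaempferol 3-O-sulfate, 5,6,7-trihydroxy-2-(4-hydroxyphenyl)-4-oxo-4H-chromen-3-yl hydrogen sulfate. It is a 2-aryl-4H-chromen-4-one: ring A carries hydroxyls at C5, C6 and C7 and hydrogen at C8, ring B is a 4-hydroxyphenyl group on C2, and pyranone ring C carries the sulfate monoester on O3. There is no stereocentre and no configurational double bond, so the problem is one of regiochemistry and of telling five oxygen atoms apart. The sensitive groups are the enol hydrogen sulfate (cleaved by acid, and self-catalysing in its free-acid form), the pyrogallol-like 5,6,7-triol (oxidised by air, fastest in base) and the chromone ring (opened at C2 by hard nucleophiles). The difficulty is that only O3 may be sulfated, although the phenols at O7 and O4' are more acidic and more nucleophilic than the chelated 3-hydroxyl. O3 must therefore enter the molecule differently from the other four oxygens, and the groups masking those four must later leave under conditions the sulfate survives. The plan rests on the position of C3, alone between the aryl-bearing C2 and the carbonyl C4 of ring C. Without C3, the atoms O1, C2, C4, C4a and C8a form the five-membered ring of a 2-arylbenzofuran-3(2H)-one (9), so ring C is that benzofuranone enlarged by one heteroatom-bearing carbon. In addition, the 5,6,7-trioxygenation with C8–H maps onto a 3,4,5-trioxygenated phenol whose two free ring positions are equivalent, so annulation onto it can give only one regioisomer.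

## Retrosynthetic reasoning

20 ⇒ 18. The last bonds cut are the four O–CH2 bonds of benzyl ethers on O5, O6, O7 and O4', leaving the sulfate as the triethylammonium salt 18. Methyl ethers are ruled out for these positions: their cleavage needs a strong Lewis acid that would also strip the sulfate, and cleaving them before sulfation would expose all five hydroxyls at once. Benzyl ethers leave by neutral hydrogenolysis, which a sulfate salt tolerates, so they are carried from the first step.

18 ⇒ 17. The S–O3 bond is cut. Flavonol 17 has one free hydroxyl, so the sulfation has no regiochemical choice to make.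

17 ⇒ 14. The C3–O bond is cut back to a C3–Br bond. Forward, bromine–lithium exchange, borate capture and oxidative 1,2-shift turn C3–Br directly into C3–OH. An alkoxide coupling is not used, because it would give a 3-alkyl ether that cannot be removed beside four benzyl ethers, and hot alkoxide or hydroxide attacks C2 of a 3-bromochromone.

14 ⇒ 10 + 11 (key disconnection). The C2–C3 and C3–C4 bonds are cut and C3 is removed as the carbene derived from 11; what remains is the 3-silyloxybenzofuran 10. The cut is made here because it forms ring C and delivers C3 with a substituent unlike every oxygen in the molecule. The position of the carbonyl relative to the halogen is fixed by where the silyloxy group sits in 10. The forward step has to add the carbene to the furan C2=C3 bond only, then open the cyclopropane with loss of bromide and of the silyl group.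

10 ⇒ 9. The Si–O bond is cut. Silylation of the enol form of 9 gives the aromatic benzofuran and removes the C2 stereocentre of 9.

9 ⇒ 7. The aryl–acyl bond (C3–C3a of the benzofuranone) is cut. Forward, an intramolecular Friedel–Crafts acylation of acid 7 closes the five-membered ketone. Both positions ortho to the ether oxygen are equivalent, so only one regioisomer can form. Activation as a mixed anhydride avoids a strong Lewis acid, which would endanger the benzyl ethers.

7 ⇒ 6 ⇒ 3 + 5. Ester hydrolysis, then the O–C bond between the phenol oxygen (future O1) and the benzylic carbon (future C2) is cut. Forward, the rhodium carbenoid of 5 inserts into the O–H bond of 3. An α-bromo ester made by radical bromination was not chosen, because the benzylic CH2 of the benzyl ether would compete.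

5 ⇒ 4 and 3 ⇒ 1. Diazo transfer to the arylacetate 4 gives 5. Oxidative aryl migration in aldehyde 1, through formate 2, gives phenol 3.

## Alternatives that were turned down

Alternative 1: The C3–C4 bond of the dihydroflavonol 3-hydroxy-5,6,7-trimethoxy-2-(4-methoxyphenyl)chroman-4-one A1 is disconnected to the dialdehyde 2,3,4-trimethoxy-6-[1-(4-methoxyphenyl)-2-oxoethoxy]benzaldehyde A2. Forward, a thiazolium-derived carbene catalyst turns one formyl group into an acyl-anion equivalent that adds to the other, closing the six-membered ring as an intramolecular crossed benzoin.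
- For: O3 arrives directly as a free secondary hydroxyl, already distinct from the aryl ether oxygens. On this point the alternative is stronger than the chosen route, which needs a separate bromine-to-oxygen exchange.
- Against: the aryl aldehyde of A2 must act as the acyl donor, but it is flanked by two ortho oxygen substituents and deactivated by three donors. The aliphatic aldehyde is more accessible to the catalyst and, being α-aryl and α-aryloxy, highly enolisable. Wrong-way coupling to the 4-hydroxychroman-3-one constitution, aldol reactions and decomposition of A2 are therefore expected. A1 also needs dehydrogenation to the flavonol level, and 3-hydroxychromanones tend to ring-contract or eliminate in that step.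
- Comparison: the chosen strategy fixes carbonyl and heteroatom positions by structure, gives ring C at the correct oxidation level, and uses a robust precursor.

Alternative 2: The O1–C8a bond of 6,7-dihydroxy-3,5-dimethoxy-2-(4-methoxyphenyl)-4H-chromen-4-one A3 is disconnected to the catechol diketone 1-(3,4-dihydroxy-2-methoxyphenyl)-2-methoxy-3-(4-methoxyphenyl)propane-1,3-dione A4. Forward, anodic two-electron oxidation of A4 gives the o-quinone; the enol oxygen adds to the quinone carbon that becomes C8a (6-endo conjugate addition), and rearomatisation gives A3.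
- For: no stoichiometric oxidant, no halogenated carbene source and no strong base. The carbon skeleton comes from ordinary acyl-transfer chemistry. On reagent economy and mildness this alternative is stronger.
- Against: A3 is again a catechol, with one more oxygen donor than A4, so over-oxidation at the electrode is likely. The quinone has several electrophilic positions and the aqueous medium competes as a nucleophile. A4 needs a 1,2,3,4-tetrasubstituted arene with one methyl ether beside two free hydroxyls, which costs several steps. Most important, O3 of A3 is a methyl ether like O5 and O4', so it is not distinguished for sulfation.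
- Comparison: the chosen strategy marks C3 with bromine and takes ring A from a symmetric phenol.

Alternative 3: Ring A of 5-hydroxy-3,6,7-trimethoxy-2-(4-methoxyphenyl)-4H-chromen-4-one A5 is disconnected at C4a–C5 to the pyranonyl cyclobutenone 2,3-dimethoxy-4-[5-methoxy-6-(4-methoxyphenyl)-4-oxo-4H-pyran-2-yl]cyclobut-2-en-1-one A6. Forward, heating opens the four-membered ring (4π) to a dienylketene, a 6π electrocyclisation onto the free pyranone carbon forms C4a–C5, and tautomerisation gives the phenol.
- For: thermal and reagent-free, with the ring A substitution pattern set unambiguously by the four-membered ring. O5 emerges as a free hydroxyl, a differentiation the chosen route does not provide.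
- Against: ring A of 20 needs no construction, since its pattern is available as a symmetric phenol. A6 requires a 2,6-disubstituted 3-alkoxypyranone and a differentiated cyclobutenone, each several steps, joined by a further coupling. O3 is again an undifferentiated methyl ether.
- Comparison: the chosen strategy is clearly shorter and delivers C3 with a unique handle.

Key step: step 7

Assumption: 1 and 4 are taken as purchasable benzyl-protected building blocks (each otherwise one O-benzylation from a catalogue phenol), and the target is taken to be wanted as the free hydrogen sulfate drawn, generated in the last operation and kept cold.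

## Route

Step 1
Reactants: 1 3,4,5-tris(benzyloxy)benzaldehyde
Product: 3 3,4,5-tris(benzyloxy)phenol, via aryl formate 2 (not isolated)
Conditions: mCPBA, CH2Cl2, 0 °C → rt; aq. Na2S2O3/NaHCO3 wash; K2CO3 (cat.), MeOH, rt
Reagents that add atoms: 3-chloroperoxybenzoic acid (mCPBA), O=C(OO)c1cccc(Cl)c1
Why: Baeyer–Villiger (Dakin-type) oxidation; the para-alkoxy group makes the aryl group migrate in the peracid adduct to give formate 2, which base-catalysed methanolysis cleaves to 3. Benzyl ethers are inert to both operations.

Step 2
Reactants: 4 methyl 2-[4-(benzyloxy)phenyl]acetate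
Product: 5 methyl 2-[4-(benzyloxy)phenyl]-2-diazoacetate
Conditions: p-ABSA, DBU, MeCN, 0 °C → rt
Reagents that add atoms: 4-acetamidobenzenesulfonyl azide (p-ABSA), CC(=O)Nc1ccc(cc1)S(=O)(=O)N=[N+]=[N-]
Why: Regitz diazo transfer; the amidine base deprotonates the benzylic α-position of the arylacetate and the enolate takes the diazo group from the sulfonyl azide. The process is ionic and leaves the benzylic CH2 of the ether untouched.

Step 3
Reactants: 3 3,4,5-tris(benzyloxy)phenol; 5 methyl 2-[4-(benzyloxy)phenyl]-2-diazoacetate
Product: 6 methyl 2-[4-(benzyloxy)phenyl]-2-[3,4,5-tris(benzyloxy)phenoxy]acetate (racemic)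
Conditions: Rh2(OAc)4 (1 mol %), CH2Cl2, rt, slow addition of 5
Reagents that add atoms: none
Why: Rhodium-carbenoid O–H insertion; the electrophilic donor/acceptor carbenoid is captured by the phenol oxygen (oxonium ylide, then proton shift) faster than it reacts with arene π-bonds or ether oxygens, forming the future O1–C2 bond. The new stereocentre is racemic and is removed in step 6.

Step 4
Reactants: 6 methyl 2-[4-(benzyloxy)phenyl]-2-[3,4,5-tris(benzyloxy)phenoxy]acetate
Product: 7 2-[4-(benzyloxy)phenyl]-2-[3,4,5-tris(benzyloxy)phenoxy]acetic acid (racemic)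
Conditions: LiOH, THF/MeOH/H2O, rt; then 1 M HCl to pH 3
Reagents that add atoms: lithium hydroxide (hydroxide oxygen), [Li+].[OH-]
Why: Saponification of an unhindered α-aryloxy methyl ester by acyl–oxygen cleavage; epimerisation at the α-carbon is irrelevant because the material is racemic.

Step 5
Reactants: 7 2-[4-(benzyloxy)phenyl]-2-[3,4,5-tris(benzyloxy)phenoxy]acetic acid
Product: 9 4,5,6-tris(benzyloxy)-2-[4-(benzyloxy)phenyl]-1-benzofuran-3(2H)-one (racemic), via mixed trifluoroacetic anhydride 8 (not isolated)
Conditions: (CF3CO)2O, CH2Cl2, 0 °C → rt; then degassed aq. NaHCO3; product kept under argon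
Reagents that add atoms: none
Why: Intramolecular Friedel–Crafts acylation through the mixed anhydride 8; the ring carbon ortho to the ether oxygen is activated by one ortho and one para benzyloxy group and attacks the acyl carbon (5-exo-trig) to close the five-membered ketone. The two ortho positions are equivalent, so only one regioisomer can form, and the absence of a strong Lewis acid spares the benzyl ethers and disfavours decarbonylation.

Step 6
Reactants: 9 4,5,6-tris(benzyloxy)-2-[4-(benzyloxy)phenyl]-1-benzofuran-3(2H)-one
Product: 10 tert-butyl(dimethyl)({4,5,6-tris(benzyloxy)-2-[4-(benzyloxy)phenyl]-1-benzofuran-3-yl}oxy)silane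
Conditions: TBSOTf, NEt3, CH2Cl2, 0 °C
Reagents that add atoms: tert-butyldimethylsilyl trifluoromethanesulfonate (TBSOTf), CC(C)(C)[Si](C)(C)OS(=O)(=O)C(F)(F)F
Why: Soft enolisation and O-silylation; the ketone enolises easily because its enol is an aromatic 3-hydroxybenzofuran, and the silyl triflate with amine base silylates oxygen. The C2 stereocentre disappears, and the bulky silyl group is chosen to resist tert-butoxide in step 7.

Step 7
Reactants: 10 tert-butyl(dimethyl)({4,5,6-tris(benzyloxy)-2-[4-(benzyloxy)phenyl]-1-benzofuran-3-yl}oxy)silane; 11 bromoform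
Product: 14 5,6,7-tris(benzyloxy)-2-[4-(benzyloxy)phenyl]-3-bromo-4H-chromen-4-one, via dibromocyclopropane adduct 12 (not isolated), via 4-silyloxybenzopyrylium bromide 13 (not isolated)
Conditions: KOC(CH3)3 (excess), toluene/hexane, −20 °C → rt
Reagents that add atoms: none
Why: Potassium tert-butoxide deprotonates 11 and the tribromomethyl anion loses bromide to give singlet dibromocarbene, which adds in a concerted [2+1] fashion to the most electron-rich π-bond of 10, the silyl enol ether C2=C3 of the furan ring, giving the cis-fused gem-dibromocyclopropane 12. The two new σ-bonds of 12 are the C2–C3 and C3–C4 bonds of the chromone, the carbene carbon becoming C3. Ionisation of the bromide that lies over the five-membered ring is concerted with disrotatory opening of the cyclopropane, which cleaves the old furan C2–C3 bond; O1 and the silyloxy oxygen take up the charge, so the allyl cation is the aromatic benzopyrylium ion 13, and bromide then removes the silyl group to leave the C4 carbonyl of 14. The closest known reaction type is the one-carbon ring expansion of cyclic silyl enol ethers to 2-halocycloalkenones by dihalocarbenes, related to the Ciamician–Dennstedt enlargement of five-membered heteroarenes. Ring C is thus not closed end to end but formed by insertion of one carbon into the existing five-membered ring, a cheletropic addition followed by a two-electron electrocyclic opening. No stereocentre remains in 14; the two stereocentres of 12 are cis by necessity and are lost on opening. The step needs chemoselectivity for the enol ether over four benzyloxyarene units and eight benzylic C–H bonds, which the much higher nucleophilicity of the doubly oxygenated tetrasubstituted alkene secures. It also needs cleavage of the ring-fusion bond and not a lateral cyclopropane bond, which the oxygen donors at both ends of that bond dictate.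

Step 8
Reactants: 14 5,6,7-tris(benzyloxy)-2-[4-(benzyloxy)phenyl]-3-bromo-4H-chromen-4-one
Product: 17 5,6,7-tris(benzyloxy)-2-[4-(benzyloxy)phenyl]-3-hydroxy-4H-chromen-4-one, via 3-lithiochromone 15 (not isolated), via lithium triisopropoxyborate 16 (not isolated)
Conditions: B(OiPr)3, THF/toluene, −78 °C; n-BuLi, −78 °C; then AcOH, 30% aq. H2O2, 0 °C → rt
Reagents that add atoms: hydrogen peroxide, OO
Why: Bromine–lithium exchange at the sp2 carbon C3 is faster at −78 °C than addition of butyllithium to the vinylogous ester carbonyl, and the 3-lithiochromone 15 is trapped at once by the borate already present to give 16. Peroxide oxidation of the C–B bond with 1,2-shift from boron to oxygen then gives O3 as the only free hydroxyl; lithiation, borate capture and oxidation is an established way to hydroxylate C3 of flavones.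

Step 9
Reactants: 17 5,6,7-tris(benzyloxy)-2-[4-(benzyloxy)phenyl]-3-hydroxy-4H-chromen-4-one
Product: 18 triethylammonium 5,6,7-tris(benzyloxy)-2-[4-(benzyloxy)phenyl]-4-oxo-4H-chromen-3-yl sulfate
Conditions: SO3·NEt3 (excess), NEt3, DMF, 50 °C
Reagents that add atoms: sulfur trioxide–triethylamine complex, CC[N+](CC)(CC)S(=O)(=O)[O-]
Why: O-Sulfation with a sulfur trioxide–amine complex; 17 has a single hydroxyl, so no regiochemical question arises. The sulfate is isolated as its stable triethylammonium salt.

Step 10
Reactants: 18 triethylammonium 5,6,7-tris(benzyloxy)-2-[4-(benzyloxy)phenyl]-4-oxo-4H-chromen-3-yl sulfate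
Product: 20 5,6,7-trihydroxy-2-(4-hydroxyphenyl)-4-oxo-4H-chromen-3-yl hydrogen sulfate (target), via debenzylated triethylammonium salt 19 (not isolated)
Conditions: H2 (1 atm), 10% Pd/C, MeOH/THF, rt, argon work-up; filter; Dowex 50W (H+ form), MeOH/H2O, 0 °C; lyophilise
Reagents that add atoms: none
Why: Catalytic hydrogenolysis cleaves the four benzyl ethers under neutral conditions that leave a sulfate monoester salt and the chromone C2=C3 bond intact. Cation exchange then converts salt 19 into the hydrogen sulfate, and cold, oxygen-free handling protects the sulfate and the 5,6,7-triol.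

## Compound list

1 | 3,4,5-tris(benzyloxy)benzaldehyde | O=Cc1cc(OCc2ccccc2)c(OCc2ccccc2)c(OCc2ccccc2)c1 | starting material
2 | 3,4,5-tris(benzyloxy)phenyl formate | O=COc1cc(OCc2ccccc2)c(OCc2ccccc2)c(OCc2ccccc2)c1 | intermediate (not isolated)
3 | 3,4,5-tris(benzyloxy)phenol | Oc1cc(OCc2ccccc2)c(OCc2ccccc2)c(OCc2ccccc2)c1 | intermediate
4 | methyl 2-[4-(benzyloxy)phenyl]acetate | COC(=O)Cc1ccc(OCc2ccccc2)cc1 | starting material
5 | methyl 2-[4-(benzyloxy)phenyl]-2-diazoacetate | COC(=O)C(=[N+]=[N-])c1ccc(OCc2ccccc2)cc1 | intermediate
6 | methyl 2-[4-(benzyloxy)phenyl]-2-[3,4,5-tris(benzyloxy)phenoxy]acetate (racemic) | COC(=O)C(Oc1cc(OCc2ccccc2)c(OCc2ccccc2)c(OCc2ccccc2)c1)c1ccc(OCc2ccccc2)cc1 | intermediate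
7 | 2-[4-(benzyloxy)phenyl]-2-[3,4,5-tris(benzyloxy)phenoxy]acetic acid (racemic) | OC(=O)C(Oc1cc(OCc2ccccc2)c(OCc2ccccc2)c(OCc2ccccc2)c1)c1ccc(OCc2ccccc2)cc1 | intermediate
8 | 2-[4-(benzyloxy)phenyl]-2-[3,4,5-tris(benzyloxy)phenoxy]acetic trifluoroacetic anhydride (racemic) | O=C(OC(=O)C(F)(F)F)C(Oc1cc(OCc2ccccc2)c(OCc2ccccc2)c(OCc2ccccc2)c1)c1ccc(OCc2ccccc2)cc1 | intermediate (not isolated)
9 | 4,5,6-tris(benzyloxy)-2-[4-(benzyloxy)phenyl]-1-benzofuran-3(2H)-one (racemic) | O=C1C(c2ccc(OCc3ccccc3)cc2)Oc2cc(OCc3ccccc3)c(OCc3ccccc3)c(OCc3ccccc3)c12 | intermediate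
10 | tert-butyl(dimethyl)({4,5,6-tris(benzyloxy)-2-[4-(benzyloxy)phenyl]-1-benzofuran-3-yl}oxy)silane | CC(C)(C)[Si](C)(C)Oc1c(-c2ccc(OCc3ccccc3)cc2)oc2cc(OCc3ccccc3)c(OCc3ccccc3)c(OCc3ccccc3)c12 | intermediate (key-step precursor)
11 | bromoform (tribromomethane) | BrC(Br)Br | starting material
12 | 4,5,6-tris(benzyloxy)-1a-[4-(benzyloxy)phenyl]-1,1-dibromo-6b-[(tert-butyldimethylsilyl)oxy]-1a,6b-dihydro-1H-cyclopropa[b][1]benzofuran (racemic, cis-fused) | CC(C)(C)[Si](C)(C)OC12c3c(OCc4ccccc4)c(OCc4ccccc4)c(OCc4ccccc4)cc3OC1(c5ccc(OCc6ccccc6)cc5)C2(Br)Br | intermediate (not isolated)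
13 | 5,6,7-tris(benzyloxy)-2-[4-(benzyloxy)phenyl]-3-bromo-4-[(tert-butyldimethylsilyl)oxy]chromenylium bromide | [Br-].CC(C)(C)[Si](C)(C)Oc1c(Br)c(-c2ccc(OCc3ccccc3)cc2)[o+]c2cc(OCc3ccccc3)c(OCc3ccccc3)c(OCc3ccccc3)c12 | intermediate (not isolated)
14 | 5,6,7-tris(benzyloxy)-2-[4-(benzyloxy)phenyl]-3-bromo-4H-chromen-4-one | O=c1c(Br)c(-c2ccc(OCc3ccccc3)cc2)oc2cc(OCc3ccccc3)c(OCc3ccccc3)c(OCc3ccccc3)c12 | intermediate (key-step product)
15 | {5,6,7-tris(benzyloxy)-2-[4-(benzyloxy)phenyl]-4-oxo-4H-chromen-3-yl}lithium | [Li]c1c(-c2ccc(OCc3ccccc3)cc2)oc2cc(OCc3ccccc3)c(OCc3ccccc3)c(OCc3ccccc3)c2c1=O | intermediate (not isolated)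
16 | lithium {5,6,7-tris(benzyloxy)-2-[4-(benzyloxy)phenyl]-4-oxo-4H-chromen-3-yl}tri(propan-2-yloxy)borate | [Li+].CC(C)O[B-](OC(C)C)(OC(C)C)c1c(-c2ccc(OCc3ccccc3)cc2)oc2cc(OCc3ccccc3)c(OCc3ccccc3)c(OCc3ccccc3)c2c1=O | intermediate (not isolated)
17 | 5,6,7-tris(benzyloxy)-2-[4-(benzyloxy)phenyl]-3-hydroxy-4H-chromen-4-one | O=c1c(O)c(-c2ccc(OCc3ccccc3)cc2)oc2cc(OCc3ccccc3)c(OCc3ccccc3)c(OCc3ccccc3)c12 | intermediate
18 | triethylammonium 5,6,7-tris(benzyloxy)-2-[4-(benzyloxy)phenyl]-4-oxo-4H-chromen-3-yl sulfate | CC[NH+](CC)CC.[O-]S(=O)(=O)Oc1c(-c2ccc(OCc3ccccc3)cc2)oc2cc(OCc3ccccc3)c(OCc3ccccc3)c(OCc3ccccc3)c2c1=O | intermediate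
19 | triethylammonium 5,6,7-trihydroxy-2-(4-hydroxyphenyl)-4-oxo-4H-chromen-3-yl sulfate | CC[NH+](CC)CC.[O-]S(=O)(=O)Oc1c(-c2ccc(O)cc2)oc2cc(O)c(O)c(O)c2c1=O | intermediate (not isolated)
20 | 5,6,7-trihydroxy-2-(4-hydroxyphenyl)-4-oxo-4H-chromen-3-yl hydrogen sulfate | O=c1c(OS(=O)(=O)O)c(-c2ccc(O)cc2)oc2cc(O)c(O)c(O)c12 | target

## Step count and least certain steps

Total step count: 10. Longest linear sequence: 9 steps (4 → 5 → 6 → 7 → 9 → 10 → 14 → 17 → 18 → 20; equally long from 1 through 3).

Step 7 (key step). Three processes are the most likely to go wrong.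
- tert-Butoxide may remove the silyl group before the carbene adds. The resulting enolate would then be attacked by the carbene at C2 (dibromomethylation) and not cyclopropanated.
- Addition to the hindered tetrasubstituted double bond may be slow, so that the carbene is consumed by tert-butoxide or by insertion into benzylic C–H bonds.
- tert-Butoxide may add to C2 of the product.

Fallback: abandon the carbene insertion and close ring C by oxa-Michael addition, setting out from 3 and coming back at 17. C-Acetylation of 3 ortho to the hydroxyl (Ac2O, BF3·OEt2; both ortho positions are equivalent) should give 1-[2-hydroxy-4,5,6-tris(benzyloxy)phenyl]ethan-1-one F1. Claisen–Schmidt condensation with 4-(benzyloxy)benzaldehyde (KOH, EtOH) should give (E)-3-[4-(benzyloxy)phenyl]-1-[2-hydroxy-4,5,6-tris(benzyloxy)phenyl]prop-2-en-1-one F2. Iodine in DMSO at elevated temperature should cyclise and dehydrogenate it to 5,6,7-tris(benzyloxy)-2-[4-(benzyloxy)phenyl]-4H-chromen-4-one F3. Lithiation of F3 at C3 with LiN(iPr)2 at −78 °C, capture with B(OMe)3 and oxidation with H2O2/AcOH would then give 17.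

Step 5. The α-carbon of 7 carries an aryloxy and a 4-alkoxyphenyl group, so the activated acyl species may lose carbon monoxide or ionise at the benzylic C–O bond before it cyclises. Acid-promoted loss or migration of a benzyl group and air oxidation of the product at C2 are further risks.

Fallback: form the aryl–acyl bond intermolecularly with an acyl donor that has no α-heteroatom and close the ring by C–O bond formation, setting out from 3 and coming back at 9. C-Acylation of 3 with commercial 2-[4-(benzyloxy)phenyl]acetic acid in BF3·OEt2 at the lowest effective temperature should give 2-[4-(benzyloxy)phenyl]-1-[2-hydroxy-4,5,6-tris(benzyloxy)phenyl]ethan-1-one F4. Side-chain bromination with CuBr2 in EtOAc/CHCl3 at reflux should give 2-[4-(benzyloxy)phenyl]-2-bromo-1-[2-hydroxy-4,5,6-tris(benzyloxy)phenyl]ethan-1-one F5. K2CO3 in acetone then closes the ring by intramolecular O-alkylation to 9.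

Step 8. Butyllithium may add to the C4 carbonyl in competition with the exchange. The 3-lithiochromone may also open by β-elimination of the O1 phenoxide, or be protonated before the borate traps it.

Fallback: make the C3–O bond by palladium catalysis without a carbanion, setting out from 14 and coming back at 17. Coupling of 14 with (E)-benzaldoxime as a hydroxide surrogate (Pd2(dba)3, tBuBrettPhos, Cs2CO3, DMF, 80 °C) should give (E)-benzaldehyde O-{5,6,7-tris(benzyloxy)-2-[4-(benzyloxy)phenyl]-4-oxo-4H-chromen-3-yl}oxime F6. Under the same carbonate conditions F6 fragments to the caesium salt of 17, which acidic work-up converts into 17.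

Step 10. The sulfate may be hydrolysed once the counter-ion is exchanged for a proton, or earlier if the hydrogenolysis medium turns acidic. The chelated 5-O-benzyl group may be cleaved slowly, and the 5,6,7-triol may be oxidised by air.

Fallback: carry the sulfate through the hydrogenolysis as a neutral, alkyl-protected diester and release it with a nucleophile, setting out from 17 and coming back at 20. Deprotonation of 17 with NaN(SiMe3)2 in THF at −78 °C and reaction with isobutyl chlorosulfate should give 5,6,7-tris(benzyloxy)-2-[4-(benzyloxy)phenyl]-4-oxo-4H-chromen-3-yl 2-methylpropyl sulfate F7. Hydrogenolysis (H2, 10% Pd/C) should give 5,6,7-trihydroxy-2-(4-hydroxyphenyl)-4-oxo-4H-chromen-3-yl 2-methylpropyl sulfate F8. NaI in acetone at 55 °C dealkylates F8 to sodium 5,6,7-trihydroxy-2-(4-hydroxyphenyl)-4-oxo-4H-chromen-3-yl sulfate F9, and cold cation exchange (H+ form) gives 20.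

## Further compounds

F1 | step 7 | 1-[2-hydroxy-4,5,6-tris(benzyloxy)phenyl]ethan-1-one | CC(=O)c1c(O)cc(OCc2ccccc2)c(OCc2ccccc2)c1OCc1ccccc1
F2 | step 7 | (E)-3-[4-(benzyloxy)phenyl]-1-[2-hydroxy-4,5,6-tris(benzyloxy)phenyl]prop-2-en-1-one | O=C(/C=C/c1ccc(OCc2ccccc2)cc1)c1c(O)cc(OCc2ccccc2)c(OCc2ccccc2)c1OCc1ccccc1
F3 | step 7 | 5,6,7-tris(benzyloxy)-2-[4-(benzyloxy)phenyl]-4H-chromen-4-one | O=c1cc(-c2ccc(OCc3ccccc3)cc2)oc2cc(OCc3ccccc3)c(OCc3ccccc3)c(OCc3ccccc3)c12
F4 | step 5 | 2-[4-(benzyloxy)phenyl]-1-[2-hydroxy-4,5,6-tris(benzyloxy)phenyl]ethan-1-one | O=C(Cc1ccc(OCc2ccccc2)cc1)c1c(O)cc(OCc2ccccc2)c(OCc2ccccc2)c1OCc1ccccc1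
F5 | step 5 | 2-[4-(benzyloxy)phenyl]-2-bromo-1-[2-hydroxy-4,5,6-tris(benzyloxy)phenyl]ethan-1-one (racemic) | O=C(C(Br)c1ccc(OCc2ccccc2)cc1)c1c(O)cc(OCc2ccccc2)c(OCc2ccccc2)c1OCc1ccccc1
F6 | step 8 | (E)-benzaldehyde O-{5,6,7-tris(benzyloxy)-2-[4-(benzyloxy)phenyl]-4-oxo-4H-chromen-3-yl}oxime | O=c1c(O/N=C/c2ccccc2)c(-c2ccc(OCc3ccccc3)cc2)oc2cc(OCc3ccccc3)c(OCc3ccccc3)c(OCc3ccccc3)c12
F7 | step 10 | 5,6,7-tris(benzyloxy)-2-[4-(benzyloxy)phenyl]-4-oxo-4H-chromen-3-yl 2-methylpropyl sulfate | CC(C)COS(=O)(=O)Oc1c(-c2ccc(OCc3ccccc3)cc2)oc2cc(OCc3ccccc3)c(OCc3ccccc3)c(OCc3ccccc3)c2c1=O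
F8 | step 10 | 5,6,7-trihydroxy-2-(4-hydroxyphenyl)-4-oxo-4H-chromen-3-yl 2-methylpropyl sulfate | CC(C)COS(=O)(=O)Oc1c(-c2ccc(O)cc2)oc2cc(O)c(O)c(O)c2c1=O
F9 | step 10 | sodium 5,6,7-trihydroxy-2-(4-hydroxyphenyl)-4-oxo-4H-chromen-3-yl sulfate | [Na+].[O-]S(=O)(=O)Oc1c(-c2ccc(O)cc2)oc2cc(O)c(O)c(O)c2c1=O
A1 | alternative 1 | 3-hydroxy-5,6,7-trimethoxy-2-(4-methoxyphenyl)chroman-4-one (mixture of stereoisomers) | COc1ccc(cc1)C1Oc2cc(OC)c(OC)c(OC)c2C(=O)C1O
A2 | alternative 1 | 2,3,4-trimethoxy-6-[1-(4-methoxyphenyl)-2-oxoethoxy]benzaldehyde (racemic) | COc1ccc(cc1)C(C=O)Oc1cc(OC)c(OC)c(OC)c1C=O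
A3 | alternative 2 | 6,7-dihydroxy-3,5-dimethoxy-2-(4-methoxyphenyl)-4H-chromen-4-one | COc1ccc(cc1)-c1oc2cc(O)c(O)c(OC)c2c(=O)c1OC
A4 | alternative 2 | 1-(3,4-dihydroxy-2-methoxyphenyl)-2-methoxy-3-(4-methoxyphenyl)propane-1,3-dione | COc1ccc(cc1)C(=O)C(OC)C(=O)c1ccc(O)c(O)c1OC
A5 | alternative 3 | 5-hydroxy-3,6,7-trimethoxy-2-(4-methoxyphenyl)-4H-chromen-4-one | COc1ccc(cc1)-c1oc2cc(OC)c(OC)c(O)c2c(=O)c1OC
A6 | alternative 3 | 2,3-dimethoxy-4-[5-methoxy-6-(4-methoxyphenyl)-4-oxo-4H-pyran-2-yl]cyclobut-2-en-1-one (racemic) | COc1ccc(cc1)-c1oc(cc(=O)c1OC)C1C(=O)C(OC)=C1OC
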